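(The runs were generated by integration on assumed constants; noise was put on by code.)

75.0% of the two substrates together was what the reagent could convert in each of eta, alpha and theta, because each product takes one reagent and 0.0750 M stood against 0.050 M of each substrate, so the reagent was the limiting reagent.

| flask | left-handed substrate | right-handed substrate | reagent | free catalyst | temperature | remark | time |
|---|---|---|---|---|---|---|---|
| oak | 0.050 M | 0.050 M | 0.075 M | 2.5 mM | 55 °C | run made earlier |  |
| alder | 0.050 M | 0.050 M | 0.075 M | 10 mM | 88 °C | run made earlier |  |
| eta | 0.050 M | 0.050 M | 0.0750 M | 5.0 mM | 100 °C |  | 5.0 h |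
| alpha | 0.050 M | 0.050 M | 0.0750 M | 5.0 mM | 70 °C |  | 5.0 h |
| theta | 0.050 M | 0.050 M | 0.0750 M | 5.0 mM | 40 °C |  | 5.0 h |

- oak (time / h: left-handed product / %, right-handed product / %): 5.00: 44, 29; 8.00: 43, 35; 15.0: 42, 32; 30.0: 44, 32; 60.0: 43, 32
- alder (time / h: left-handed product / %, right-handed product / %): 0.833: 25, 49; 2.50: 29, 48; 5.00: 27, 48; 8.00: 26, 47; 10.0: 34, 48

(scatter of a reading: 2 percentage points)

- which flask leads in excess of left-handed product over right-handed product ("all alike" within 1.5 percentage points) (eta / alpha / theta / all alike)
- excess of left-handed product over right-handed product at the end, eta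
- excess of left-handed product over right-handed product at the end, alpha
- excess of left-handed product over right-handed product at the end, theta

- free catalyst is single-handed; left-handed substrate and right-handed substrate are mirror images of each other, charged as a racemate, each of them at the stated concentration
- the numbers in the tables scatter with a standard deviation of 2 percentage points
- reactions considered so far: reagent + catalyst intermediate B -> free catalyst + right-handed product; free catalyst + left-handed substrate <-> catalyst intermediate A; free catalyst -> spent catalyst; reagent + catalyst intermediate A -> free catalyst + left-handed product; free catalyst + right-handed substrate <-> catalyst intermediate B; left-handed substrate <-> right-handed substrate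
- an excess is below zero if the other one leads

I took the excess as left-handed minus right-handed product over their sum, the enantiomeric excess. Each product draws on its own substrate, which brings 50.0% of the two together, and neither earlier run showed a product clearly above that, so I assumed the substrates crossed over slowly. I called that 75.0% the ceiling. With left-handed product at 50.0% and the ceiling reached, right-handed product stands at 25.0%. That gave my lid, the excess of a flask that has reached its ceiling with one product at 50.0%, (1 − ceiling)/ceiling: 33.3%. So, on those assumptions, plus and minus 33.3% bounded the answer from above and below.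

The readings tightened this. Oak at 55 °C read 43% and 32% at 60.0 h, a read excess of 14.7%. Alder at 88 °C read 27% and 48% at 5.00 h, a read excess of −28.0%. Both carry the scatter. Reading this as a trend with temperature, though the catalyst differed too, I put theta between 14.7% and the upper lid, alpha between −28.0% and 14.7%, and eta between −28.0% and the lower lid. All this assumed the ceiling reached by 5.0 h, which I could not vouch for in theta.

The forecast gave −24% for eta, −5% for alpha and 23% for theta, with theta leading, on the ground that “Selectivity inverts with temperature”. Its figures are plain differences of the two percentages, mine are ratios to their sum. As numbers, its alpha and theta lay inside my bracket; its eta lay outside, above −28.0%.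

    reagent + catalyst intermediate B → free catalyst + right-handed product (k = 49.0 M⁻¹ min⁻¹, Ea = 76.0 kJ mol⁻¹)
    free catalyst + left-handed substrate ⇌ catalyst intermediate A (K = 17.0 M⁻¹, k = 610 M⁻¹ min⁻¹, Ea = 37.0 kJ mol⁻¹, ΔH = −46.0 kJ mol⁻¹)
    free catalyst → spent catalyst (k = 0.0190 min⁻¹, Ea = 123 kJ mol⁻¹)
    reagent + catalyst intermediate A → free catalyst + left-handed product (k = 130 M⁻¹ min⁻¹, Ea = 37.0 kJ mol⁻¹)
    free catalyst + right-handed substrate ⇌ catalyst intermediate B (K = 450 M⁻¹, k = 2200 M⁻¹ min⁻¹, Ea = 56.0 kJ mol⁻¹, ΔH = −13.0 kJ mol⁻¹)
    left-handed substrate ⇌ right-handed substrate (k = 0.0350 min⁻¹, Ea = 100 kJ mol⁻¹)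
    (constants at 100 °C)

The flasks gave −50.0% in eta, −5.06% in alpha and 37.6% in theta, so theta led. Eta's right-handed product stood at 56.3% at 5.00 h, above the 50.0% charged as its own substrate, so substrate had crossed hands. Theta passed the lid with 16.3% of its reagent still there at 5.00 h. At 50.0 h, with reagent at 0%, theta stood at 32.0%, under the lid of 33.3%.

Take theta with 0.30 M of reagent, which covers both substrates. The ceiling becomes 100% and the lid falls to 0%. That flask gave 0.0508%, with right-handed product at 50.0%.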